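**Plan**

- Flavan units are numbered 1 (top, free C8) to 4 (bottom, C4 is CH2). The last cuts are the nineteen O-benzyl bonds and the C3–O bond of unit 2, which goes back to a C3–Si bond.
- Key cut: ring C of unit 2 at C4–C4a, C3–C4 and O1–C2. This is possible because C4 of unit 2 is a diarylmethine carbon between C4a of its own ring A and C8 of ring A of unit 3, so it maps onto a C8 aldehyde carbon of a lower dimer. O1 is the ring-A phenol oxygen ortho to C4a, and C2–C3 with ring B come from a (Z)-β-silylstyrene.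
- The two other interflavan bonds (C4 of unit 1 to the future C8 of unit 2, and C4 of unit 3 to C8 of unit 4) are cut into a benzylated flavan-4-yl cation and an arene.
- Forward: epicatechin is benzylated and activated at C4. One portion is brominated at C8, coupled to the monomer and formylated (units 3 and 4); the other is arylated with 3,5-bis(benzyloxy)phenol (unit 1 plus ring A of unit 2). The annulation then closes ring C of unit 2, followed by Si→OH exchange and debenzylation.
- Stereochemistry: C2/C3 of units 1, 3 and 4 come from (−)-epicatechin. C4 of units 1 and 3 is set by attack anti to the 3-benzyloxy group. In unit 2, C2/C3 cis comes from the (Z)-alkene, C3/C4 trans from exo approach, the absolute sense from a chiral phosphoric acid, and C–Si becomes C–O with retention.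

Key step: step 11

Assumption: the (R) enantiomer of the phosphoric acid is taken as the one that directs the alkene to the required face of the o-quinone methide; for fragments of this size the sense of induction cannot be predicted with certainty.

**Route**

Step 1
Reactants: 1 (−)-epicatechin
Product: 2 5,7,3′,4′-tetra-O-benzyl-(−)-epicatechin (3-OH free)
Conditions: BnBr (4.4 equiv), K2CO3, DMF, 0 °C → rt
Reagents that add atoms: benzyl bromide BrCc1ccccc1
Why: Williamson etherification with a carbonate base alkylates the four phenols but not the much less acidic secondary alcohol, and no stereocentre is involved.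

Step 2
Reactants: 2 5,7,3′,4′-tetra-O-benzyl-(−)-epicatechin
Product: 3 3,5,7,3′,4′-penta-O-benzyl-(−)-epicatechin
Conditions: NaH, BnBr, DMF, 0 °C → rt
Reagents that add atoms: benzyl bromide BrCc1ccccc1
Why: Williamson etherification of the C3 alkoxide, which leaves C2 and C3 untouched because neither C–H bond is acidic under these conditions.

Step 3
Reactants: 3 3,5,7,3′,4′-penta-O-benzyl-(−)-epicatechin
Product: 4 4β-(2-ethoxyethoxy)-3,5,7,3′,4′-penta-O-benzylepicatechin (C4 ether trans to the 3-benzyloxy group)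
Conditions: DDQ (2 equiv), 2-ethoxyethanol (5 equiv), CH2Cl2, rt, dark
Reagents that add atoms: 2-ethoxyethanol CCOCCO
Why: DDQ-mediated benzylic oxidation removes hydride from C4, the cation is stabilised by the 5,7-dialkoxy ring A and is captured by the alcohol on the face opposite the 3-benzyloxy group, while plain benzyl ethers resist DDQ.

Step 4
Reactants: 4 4β-(2-ethoxyethoxy)-3,5,7,3′,4′-penta-O-benzylepicatechin
Product: 5 8-bromo-4β-(2-ethoxyethoxy)-3,5,7,3′,4′-penta-O-benzylepicatechin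
Conditions: NBS (1.05 equiv), CH2Cl2, −78 → −20 °C
Reagents that add atoms: N-bromosuccinimide O=C1CCC(=O)N1Br
Why: electrophilic aromatic bromination takes place on the phloroglucinol-type ring A at C8, the position established as most reactive in benzylated flavan-3-ols, and the bromine later serves as cap and formyl precursor.

Step 5
Reactants: 5 8-bromo-4β-(2-ethoxyethoxy)-3,5,7,3′,4′-penta-O-benzylepicatechin; 3 3,5,7,3′,4′-penta-O-benzyl-(−)-epicatechin (3 equiv)
Product: 6 deca-O-benzyl 8-bromoepicatechin-(4β→8)-epicatechin (bromine on C8 of the upper unit)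
Conditions: Me3SiOTf (0.2 equiv), CH2Cl2, −78 → −40 °C; Et3N quench
Reagents that add atoms: none
Why: Lewis-acid ionisation of the C4 ether gives the flavan-4-yl cation, which undergoes Friedel–Crafts alkylation at C8 of 3 anti to the 3-benzyloxy group (4β), while the C8 bromine stops the electrophile from condensing with itself.

Step 6
Reactants: 6 deca-O-benzyl 8-bromoepicatechin-(4β→8)-epicatechin
Product: 8 deca-O-benzyl epicatechin-(4β→8)-epicatechin 8-carbaldehyde (CHO on C8 of the upper unit), via aryllithium 7 (not isolated)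
Conditions: n-BuLi (1.1 equiv), THF, −78 °C; DMF, −78 → 0 °C; H2O
Reagents that add atoms: N,N-dimethylformamide CN(C)C=O
Why: bromine–lithium exchange at −78 °C outruns deprotonation of the benzyl ethers and the 2,6-dialkoxyaryllithium is formylated by DMF (Bouveault-type formylation) without touching a stereocentre.

Step 7
Reactants: 4 4β-(2-ethoxyethoxy)-3,5,7,3′,4′-penta-O-benzylepicatechin; 9 3,5-bis(benzyloxy)phenol (4 equiv)
Product: 10 4β-[2-hydroxy-4,6-bis(benzyloxy)phenyl]-3,5,7,3′,4′-penta-O-benzylepicatechin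
Conditions: Me3SiOTf (0.2 equiv), CH2Cl2, −78 → −20 °C; Et3N quench
Reagents that add atoms: none
Why: Friedel–Crafts capture of the same flavan-4-yl cation anti to the 3-benzyloxy group, at one of the two equivalent positions ortho to the hydroxyl, which are less hindered than the position between the two benzyloxy groups and are also reached from any O-alkylated ether by reversible ionisation and Fries-type O→C migration.

Step 8
Reactants: 11 3,4-bis(benzyloxy)benzaldehyde
Product: 12 1,2-bis(benzyloxy)-4-(2,2-dibromoethenyl)benzene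
Conditions: CBr4 (2 equiv), PPh3 (4 equiv), CH2Cl2, 0 °C
Reagents that add atoms: carbon tetrabromide BrC(Br)(Br)Br
Why: Corey–Fuchs dibromo-olefination of an aromatic aldehyde by the ylide formed from CBr4 and PPh3.

Step 9
Reactants: 12 1,2-bis(benzyloxy)-4-(2,2-dibromoethenyl)benzene; 13 benzyl(chloro)dimethylsilane
Product: 15 benzyl{[3,4-bis(benzyloxy)phenyl]ethynyl}dimethylsilane, via lithium acetylide 14 (not isolated)
Conditions: n-BuLi (2.1 equiv), THF, −78 → 0 °C; then 13, −78 °C → rt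
Reagents that add atoms: none
Why: second stage of the Corey–Fuchs sequence (exchange, Fritsch–Buttenberg–Wiechell rearrangement, deprotonation) gives the lithium acetylide, which is silylated at carbon by the chlorosilane.

Step 10
Reactants: 15 benzyl{[3,4-bis(benzyloxy)phenyl]ethynyl}dimethylsilane
Product: 17 benzyl{(Z)-2-[3,4-bis(benzyloxy)phenyl]ethenyl}dimethylsilane, via vinylalane 16 (not isolated)
Conditions: i-Bu2AlH (1.2 equiv), N-methylpyrrolidine (1.2 equiv), toluene/heptane, 60 °C; then aqueous KNaC4H4O6, 0 °C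
Reagents that add atoms: none
Why: syn-hydroalumination of the alkynylsilane places aluminium on the silicon-bearing carbon, the amine donor prevents cis-to-trans isomerisation of the vinylalane, and protonolysis with retention gives the (Z)-vinylsilane.

Step 11
Reactants: 10 4β-[2-hydroxy-4,6-bis(benzyloxy)phenyl]-3,5,7,3′,4′-penta-O-benzylepicatechin; 8 deca-O-benzyl epicatechin-(4β→8)-epicatechin 8-carbaldehyde; 17 benzyl{(Z)-2-[3,4-bis(benzyloxy)phenyl]ethenyl}dimethylsilane (3 equiv)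
Product: 20 nonadeca-O-benzyl tetramer carrying benzyldimethylsilyl on C3 of unit 2 (2,3-cis and 3,4-trans), via benzodioxaborin 18 (not isolated), via o-quinone methide 19 (not isolated)
Conditions: PhB(OH)2 (1.2 equiv), EtCO2H (0.3 equiv), 4 Å MS, toluene, 80 °C; then 17, (R)-3,3′-bis(2,4,6-triisopropylphenyl)-1,1′-binaphthyl-2,2′-diyl hydrogen phosphate (20 mol %), 0 °C → rt; filtration and chromatography without aqueous work-up
Reagents that add atoms: none
Why: Proposed new method: PhB(OH)2 esterifies the ring-A phenol of 10 and binds the aldehyde of 8, so that C4a, the only free position ortho to that oxygen, attacks the carbonyl carbon through a six-membered boron-templated transition state to give benzodioxaborin 18 with loss of water to the sieves, and the phosphoric acid then ionises the C4–O bond, which the two trioxygenated aryl groups on C4 make labile, to the o-quinone methide 19 held in a chiral hydrogen-bonded ion pair. The silicon-bearing carbon of 17 bonds to C4 because the charge developing at C2 is stabilised by the β C–Si bond and by the 3,4-dialkoxyphenyl group, and the quinone methide oxygen closes on C2 from the same face of the alkene, so ring C of unit 2 is formed as a six-membered ring by an asynchronous inverse-electron-demand hetero-[4+2] cycloaddition (C3–C4 first, O1–C2 second), while boron departs carrying the former aldehyde oxygen and ends in the dry medium as the anhydride of phenylboronic acid, triphenylboroxine. The closest known reactions are the phenylboronic-acid-mediated ortho-hydroxyalkylation of phenols to 4H-1,3,2-benzodioxaborins and the acid-promoted [4+2] cycloaddition of o-quinone methides with styrenes; a vinylsilane as the two-carbon partner and fragments of this size are new. C2 and C3 become cis because the (Z) geometry of 17 is carried through the suprafacial addition, C3 and C4 become trans because the alkene approaches exo with the hydrogen, not the silyl group, of the attacking carbon lodged between the two aryl groups on C4, and the absolute configuration at C4 (and with it C2 and C3) rests on the phosphate shielding one face of 19, helped by the C4 stereocentre of unit 1 next to the reacting ring. The step needs ring closure to outrun loss of silicon from the β-silyl cation, which the neighbouring oxygen nucleophile and the absence of external nucleophiles in toluene should secure, and 20 cannot be alkylated again because it has no free phenol.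

Step 12
Reactants: 20 nonadeca-O-benzyl tetramer carrying benzyldimethylsilyl on C3 of unit 2
Product: 22 nonadeca-O-benzyl derivative of the target tetramer (free 3-OH in unit 2), via silanol 21 (not isolated)
Conditions: Bu4NF (3 equiv), THF, 0 °C; then KHCO3, 30% H2O2, MeOH/THF, rt
Reagents that add atoms: hydrogen peroxide OO
Why: Tamao–Fleming oxidation, in which fluoride expels the benzyl group from silicon as toluene and the resulting silanol adds hydroperoxide and undergoes 1,2-migration of C3 from silicon to oxygen with retention, while benzyl ethers and fully etherified arenes are inert to basic peroxide.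

Step 13
Reactants: 22 nonadeca-O-benzyl derivative of the target tetramer
Product: 23 epicatechin-(4β→8)-epicatechin-(4β→8)-epicatechin-(4β→8)-epicatechin (the target)
Conditions: H2 (1 atm), Pd(OH)2/C, THF/MeOH/H2O, rt
Reagents that add atoms: none
Why: catalytic hydrogenolysis cleaves all nineteen benzyl ethers under neutral conditions that leave the acid-sensitive interflavan bonds and the twelve stereocentres unchanged.

**Compound list**

1 | (−)-epicatechin | Oc1cc(O)c2c(c1)O[C@H](c1ccc(O)c(O)c1)[C@H](O)C2 | starting material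

2 | 5,7,3′,4′-tetra-O-benzyl-(−)-epicatechin | C(c3ccccc3)Oc1cc(OCc3ccccc3)c2c(c1)O[C@H](c1ccc(OCc3ccccc3)c(OCc3ccccc3)c1)[C@H](O)C2 | intermediate

3 | 3,5,7,3′,4′-penta-O-benzyl-(−)-epicatechin | C(c3ccccc3)Oc1cc(OCc3ccccc3)c2c(c1)O[C@H](c1ccc(OCc3ccccc3)c(OCc3ccccc3)c1)[C@H](OCc3ccccc3)C2 | intermediate

4 | 4β-(2-ethoxyethoxy)-3,5,7,3′,4′-penta-O-benzylepicatechin (C4 ether trans to 3-OBn) | C(c3ccccc3)Oc1cc(OCc3ccccc3)c2c(c1)O[C@H](c1ccc(OCc3ccccc3)c(OCc3ccccc3)c1)[C@H](OCc3ccccc3)[C@H]2OCCOCC | intermediate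

5 | 8-bromo-4β-(2-ethoxyethoxy)-3,5,7,3′,4′-penta-O-benzylepicatechin | C(c3ccccc3)Oc1cc(OCc3ccccc3)c2c(c1Br)O[C@H](c1ccc(OCc3ccccc3)c(OCc3ccccc3)c1)[C@H](OCc3ccccc3)[C@H]2OCCOCC | intermediate

6 | deca-O-benzyl 8-bromoepicatechin-(4β→8)-epicatechin (Br on C8 of the upper unit) | Brc1c(OCc3ccccc3)cc(OCc3ccccc3)c2c1O[C@H](c1ccc(OCc3ccccc3)c(OCc3ccccc3)c1)[C@H](OCc3ccccc3)[C@H]2c1c(OCc3ccccc3)cc(OCc3ccccc3)c2c1O[C@H](c1ccc(OCc3ccccc3)c(OCc3ccccc3)c1)[C@H](OCc3ccccc3)C2 | intermediate

7 | aryllithium from 6 (Li on C8 of the upper unit) | [Li]c1c(OCc3ccccc3)cc(OCc3ccccc3)c2c1O[C@H](c1ccc(OCc3ccccc3)c(OCc3ccccc3)c1)[C@H](OCc3ccccc3)[C@H]2c1c(OCc3ccccc3)cc(OCc3ccccc3)c2c1O[C@H](c1ccc(OCc3ccccc3)c(OCc3ccccc3)c1)[C@H](OCc3ccccc3)C2 | intermediate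

8 | deca-O-benzyl epicatechin-(4β→8)-epicatechin 8-carbaldehyde (CHO on C8 of the upper unit) | O=Cc1c(OCc3ccccc3)cc(OCc3ccccc3)c2c1O[C@H](c1ccc(OCc3ccccc3)c(OCc3ccccc3)c1)[C@H](OCc3ccccc3)[C@H]2c1c(OCc3ccccc3)cc(OCc3ccccc3)c2c1O[C@H](c1ccc(OCc3ccccc3)c(OCc3ccccc3)c1)[C@H](OCc3ccccc3)C2 | intermediate

9 | 3,5-bis(benzyloxy)phenol | Oc1cc(OCc2ccccc2)cc(OCc2ccccc2)c1 | starting material

10 | 4β-[2-hydroxy-4,6-bis(benzyloxy)phenyl]-3,5,7,3′,4′-penta-O-benzylepicatechin | C(c3ccccc3)Oc1cc(OCc3ccccc3)c2c(c1)O[C@H](c1ccc(OCc3ccccc3)c(OCc3ccccc3)c1)[C@H](OCc3ccccc3)[C@H]2c1c(OCc3ccccc3)cc(OCc3ccccc3)cc1O | intermediate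

11 | 3,4-bis(benzyloxy)benzaldehyde | O=Cc1ccc(OCc2ccccc2)c(OCc2ccccc2)c1 | starting material

12 | 1,2-bis(benzyloxy)-4-(2,2-dibromoethenyl)benzene | BrC(Br)=Cc1ccc(OCc2ccccc2)c(OCc2ccccc2)c1 | intermediate

13 | benzyl(chloro)dimethylsilane | C[Si](C)(Cl)Cc1ccccc1 | starting material

14 | lithium [3,4-bis(benzyloxy)phenyl]acetylide | [Li]C#Cc1ccc(OCc2ccccc2)c(OCc2ccccc2)c1 | intermediate

15 | benzyl{[3,4-bis(benzyloxy)phenyl]ethynyl}dimethylsilane | C[Si](C)(Cc1ccccc1)C#Cc1ccc(OCc2ccccc2)c(OCc2ccccc2)c1 | intermediate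

16 | vinylalane: diisobutylaluminium on the silicon-bearing alkene carbon, silyl and aryl groups cis | C[Si](C)(Cc1ccccc1)/C(=C\c1ccc(OCc2ccccc2)c(OCc2ccccc2)c1)[Al](CC(C)C)CC(C)C | intermediate

17 | benzyl{(Z)-2-[3,4-bis(benzyloxy)phenyl]ethenyl}dimethylsilane | C[Si](C)(Cc1ccccc1)/C=C\c1ccc(OCc2ccccc2)c(OCc2ccccc2)c1 | intermediate

18 | 2-phenyl-4H-1,3,2-benzodioxaborin joining 10 and 8: boron bridges the phenol oxygen and the former aldehyde oxygen; the acetal carbon (future C4 of unit 2) carries ring A of unit 3 and is formed as both epimers | C(c3ccccc3)Oc1cc(OCc3ccccc3)c2c(c1)O[C@H](c1ccc(OCc3ccccc3)c(OCc3ccccc3)c1)[C@H](OCc3ccccc3)[C@H]2c1c(OCc3ccccc3)cc(OCc3ccccc3)c4c1OB(c5ccccc5)OC4c1c(OCc3ccccc3)cc(OCc3ccccc3)c2c1O[C@H](c1ccc(OCc3ccccc3)c(OCc3ccccc3)c1)[C@H](OCc3ccccc3)[C@H]2c1c(OCc3ccccc3)cc(OCc3ccccc3)c2c1O[C@H](c1ccc(OCc3ccccc3)c(OCc3ccccc3)c1)[C@H](OCc3ccccc3)C2 | intermediate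

19 | o-quinone methide: ring A of unit 2 as a 6-methylenecyclohexa-2,4-dienone whose exocyclic carbon (C4) bears ring A of unit 3; drawn as the E isomer, aryl anti to C=O | C(c3ccccc3)Oc1cc(OCc3ccccc3)c2c(c1)O[C@H](c1ccc(OCc3ccccc3)c(OCc3ccccc3)c1)[C@H](OCc3ccccc3)[C@H]2C1=C(OCc3ccccc3)C=C(OCc3ccccc3)/C(C1=O)=C\c1c(OCc3ccccc3)cc(OCc3ccccc3)c2c1O[C@H](c1ccc(OCc3ccccc3)c(OCc3ccccc3)c1)[C@H](OCc3ccccc3)[C@H]2c1c(OCc3ccccc3)cc(OCc3ccccc3)c2c1O[C@H](c1ccc(OCc3ccccc3)c(OCc3ccccc3)c1)[C@H](OCc3ccccc3)C2 | intermediate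

20 | nonadeca-O-benzyl tetramer with benzyldimethylsilyl on C3 of unit 2 (silyl cis to the C2 aryl group, trans to the C4 aryl group) | C(c3ccccc3)Oc1cc(OCc3ccccc3)c2c(c1)O[C@H](c1ccc(OCc3ccccc3)c(OCc3ccccc3)c1)[C@H](OCc3ccccc3)[C@H]2c1c(OCc3ccccc3)cc(OCc3ccccc3)c2c1O[C@H](c1ccc(OCc3ccccc3)c(OCc3ccccc3)c1)[C@H]([Si](C)(C)Cc3ccccc3)[C@H]2c1c(OCc3ccccc3)cc(OCc3ccccc3)c2c1O[C@H](c1ccc(OCc3ccccc3)c(OCc3ccccc3)c1)[C@H](OCc3ccccc3)[C@H]2c1c(OCc3ccccc3)cc(OCc3ccccc3)c2c1O[C@H](c1ccc(OCc3ccccc3)c(OCc3ccccc3)c1)[C@H](OCc3ccccc3)C2 | intermediate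

21 | silanol: as 20 with hydroxydimethylsilyl on C3 of unit 2 | C(c3ccccc3)Oc1cc(OCc3ccccc3)c2c(c1)O[C@H](c1ccc(OCc3ccccc3)c(OCc3ccccc3)c1)[C@H](OCc3ccccc3)[C@H]2c1c(OCc3ccccc3)cc(OCc3ccccc3)c2c1O[C@H](c1ccc(OCc3ccccc3)c(OCc3ccccc3)c1)[C@H]([Si](C)(C)O)[C@H]2c1c(OCc3ccccc3)cc(OCc3ccccc3)c2c1O[C@H](c1ccc(OCc3ccccc3)c(OCc3ccccc3)c1)[C@H](OCc3ccccc3)[C@H]2c1c(OCc3ccccc3)cc(OCc3ccccc3)c2c1O[C@H](c1ccc(OCc3ccccc3)c(OCc3ccccc3)c1)[C@H](OCc3ccccc3)C2 | intermediate

22 | nonadeca-O-benzyl derivative of the target tetramer (free 3-OH in unit 2) | C(c3ccccc3)Oc1cc(OCc3ccccc3)c2c(c1)O[C@H](c1ccc(OCc3ccccc3)c(OCc3ccccc3)c1)[C@H](OCc3ccccc3)[C@H]2c1c(OCc3ccccc3)cc(OCc3ccccc3)c2c1O[C@H](c1ccc(OCc3ccccc3)c(OCc3ccccc3)c1)[C@H](O)[C@H]2c1c(OCc3ccccc3)cc(OCc3ccccc3)c2c1O[C@H](c1ccc(OCc3ccccc3)c(OCc3ccccc3)c1)[C@H](OCc3ccccc3)[C@H]2c1c(OCc3ccccc3)cc(OCc3ccccc3)c2c1O[C@H](c1ccc(OCc3ccccc3)c(OCc3ccccc3)c1)[C@H](OCc3ccccc3)C2 | intermediate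

23 | epicatechin-(4β→8)-epicatechin-(4β→8)-epicatechin-(4β→8)-epicatechin, the all-(4β→8)-linked (−)-epicatechin tetramer | Oc1cc(O)c2c(c1)O[C@H](c1ccc(O)c(O)c1)[C@H](O)[C@H]2c1c(O)cc(O)c2c1O[C@H](c1ccc(O)c(O)c1)[C@H](O)[C@H]2c1c(O)cc(O)c2c1O[C@H](c1ccc(O)c(O)c1)[C@H](O)[C@H]2c1c(O)cc(O)c2c1O[C@H](c1ccc(O)c(O)c1)[C@H](O)C2 | target

**Summary**

Total step count: 13. Longest linear sequence: 9 steps (1 → 2 → 3 → 4 → 5 → 6 → 8 → 20 → 22 → 23).

**Steps most likely to fail**

1. Step 11 (proposed new method). The β-silyl cation may shed silicon before the oxygen closes on C2, leaving an open 1,3-diarylpropene. The alkene may also add to the wrong face of the quinone methide or in the endo mode. The hindered, electron-rich aldehyde may condense slowly, so that the ionised intermediate is consumed by a second molecule of phenol.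
   Fallback (known chemistry only): abandon the annulation and grow the chain by repeated flavan-4-yl cation couplings with the bromine-capped electrophile 5. Setting out from 6, bromine–lithium exchange (n-BuLi, THF, −78 °C, via 7) and quenching with water should give deca-O-benzyl epicatechin-(4β→8)-epicatechin F1. Coupling of F1 with 5 (Me3SiOTf, CH2Cl2, −78 °C) should give the 8-bromo pentadeca-O-benzyl trimer F2. A second exchange, through the lithiated trimer F3, and protonation should give the pentadeca-O-benzyl trimer F4. A further coupling with 5 should give the 8-bromo icosa-O-benzyl tetramer F5. Hydrogenolysis over Pd(OH)2/C with Et3N would remove the twenty benzyl groups and the bromine together, coming back to the route at 23.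

2. Step 12. Because O1 is β to silicon, fluoride may trigger β-elimination of the ring oxygen and open ring C before the benzyl group leaves. Oxidation at the hindered secondary silicon may also stall.
   Fallback: give silicon an oxygen ligand before the annulation, so that no fluoride debenzylation is needed. Setting out from 12, the acetylide 14 would be trapped with chloropentamethyldisiloxane (C[Si](C)(C)O[Si](C)(C)Cl) to give the alkynyl disiloxane F6. Syn semihydrogenation (H2, Pd/CaCO3 poisoned with Pb(OAc)2, quinoline) should give the (Z)-vinyl disiloxane F7. Annulation with 10 and 8 as in step 11, through 18 and 19, should give the nonadeca-O-benzyl tetramer with pentamethyldisiloxanyl on C3 of unit 2 F8. Direct Tamao oxidation (KF, KHCO3, H2O2, THF/MeOH) would then come back to the route at 22.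

3. Step 7. The cation may attack the phenol para to the hydroxyl, between the two benzyloxy groups, or alkylate it twice, eroding the supply of the correct ortho isomer.
   Fallback: use a nucleophile whose three ring positions are equivalent and move the selectivity to an O-alkylation. Setting out from 4, coupling with phloroglucinol (benzene-1,3,5-triol, Me3SiOTf, THF/CH2Cl2, −40 °C) should give 4β-(2,4,6-trihydroxyphenyl)-3,5,7,3′,4′-penta-O-benzylepicatechin F9. Controlled dibenzylation (BnBr 2 equiv, K2CO3, DMF, 0 °C) should alkylate the unhindered para hydroxyl first and then one of the two equivalent hindered ortho hydroxyls, coming back to the route at 10.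

**Further compounds**

F1 | step 11 | deca-O-benzyl epicatechin-(4β→8)-epicatechin (perbenzylated dimer) | C(c3ccccc3)Oc1cc(OCc3ccccc3)c2c(c1)O[C@H](c1ccc(OCc3ccccc3)c(OCc3ccccc3)c1)[C@H](OCc3ccccc3)[C@H]2c1c(OCc3ccccc3)cc(OCc3ccccc3)c2c1O[C@H](c1ccc(OCc3ccccc3)c(OCc3ccccc3)c1)[C@H](OCc3ccccc3)C2

F2 | step 11 | pentadeca-O-benzyl trimer, three epicatechin units linked 4β→8, bromine on C8 of the top unit | Brc1c(OCc3ccccc3)cc(OCc3ccccc3)c2c1O[C@H](c1ccc(OCc3ccccc3)c(OCc3ccccc3)c1)[C@H](OCc3ccccc3)[C@H]2c1c(OCc3ccccc3)cc(OCc3ccccc3)c2c1O[C@H](c1ccc(OCc3ccccc3)c(OCc3ccccc3)c1)[C@H](OCc3ccccc3)[C@H]2c1c(OCc3ccccc3)cc(OCc3ccccc3)c2c1O[C@H](c1ccc(OCc3ccccc3)c(OCc3ccccc3)c1)[C@H](OCc3ccccc3)C2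

F3 | step 11 | lithiated trimer, lithium on C8 of the top unit (not isolated) | [Li]c1c(OCc3ccccc3)cc(OCc3ccccc3)c2c1O[C@H](c1ccc(OCc3ccccc3)c(OCc3ccccc3)c1)[C@H](OCc3ccccc3)[C@H]2c1c(OCc3ccccc3)cc(OCc3ccccc3)c2c1O[C@H](c1ccc(OCc3ccccc3)c(OCc3ccccc3)c1)[C@H](OCc3ccccc3)[C@H]2c1c(OCc3ccccc3)cc(OCc3ccccc3)c2c1O[C@H](c1ccc(OCc3ccccc3)c(OCc3ccccc3)c1)[C@H](OCc3ccccc3)C2

F4 | step 11 | pentadeca-O-benzyl trimer, three epicatechin units linked 4β→8 | C(c3ccccc3)Oc1cc(OCc3ccccc3)c2c(c1)O[C@H](c1ccc(OCc3ccccc3)c(OCc3ccccc3)c1)[C@H](OCc3ccccc3)[C@H]2c1c(OCc3ccccc3)cc(OCc3ccccc3)c2c1O[C@H](c1ccc(OCc3ccccc3)c(OCc3ccccc3)c1)[C@H](OCc3ccccc3)[C@H]2c1c(OCc3ccccc3)cc(OCc3ccccc3)c2c1O[C@H](c1ccc(OCc3ccccc3)c(OCc3ccccc3)c1)[C@H](OCc3ccccc3)C2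

F5 | step 11 | icosa-O-benzyl tetramer, four epicatechin units linked 4β→8, bromine on C8 of unit 1 | Brc1c(OCc3ccccc3)cc(OCc3ccccc3)c2c1O[C@H](c1ccc(OCc3ccccc3)c(OCc3ccccc3)c1)[C@H](OCc3ccccc3)[C@H]2c1c(OCc3ccccc3)cc(OCc3ccccc3)c2c1O[C@H](c1ccc(OCc3ccccc3)c(OCc3ccccc3)c1)[C@H](OCc3ccccc3)[C@H]2c1c(OCc3ccccc3)cc(OCc3ccccc3)c2c1O[C@H](c1ccc(OCc3ccccc3)c(OCc3ccccc3)c1)[C@H](OCc3ccccc3)[C@H]2c1c(OCc3ccccc3)cc(OCc3ccccc3)c2c1O[C@H](c1ccc(OCc3ccccc3)c(OCc3ccccc3)c1)[C@H](OCc3ccccc3)C2

F6 | step 12 | 1-{[3,4-bis(benzyloxy)phenyl]ethynyl}-1,1,3,3,3-pentamethyldisiloxane | C[Si](C)(C)O[Si](C)(C)C#Cc1ccc(OCc2ccccc2)c(OCc2ccccc2)c1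

F7 | step 12 | 1-{(Z)-2-[3,4-bis(benzyloxy)phenyl]ethenyl}-1,1,3,3,3-pentamethyldisiloxane | C[Si](C)(C)O[Si](C)(C)/C=C\c1ccc(OCc2ccccc2)c(OCc2ccccc2)c1

F8 | step 12 | nonadeca-O-benzyl tetramer with pentamethyldisiloxanyl on C3 of unit 2 (2,3-cis and 3,4-trans) | C(c3ccccc3)Oc1cc(OCc3ccccc3)c2c(c1)O[C@H](c1ccc(OCc3ccccc3)c(OCc3ccccc3)c1)[C@H](OCc3ccccc3)[C@H]2c1c(OCc3ccccc3)cc(OCc3ccccc3)c2c1O[C@H](c1ccc(OCc3ccccc3)c(OCc3ccccc3)c1)[C@H]([Si](C)(C)O[Si](C)(C)C)[C@H]2c1c(OCc3ccccc3)cc(OCc3ccccc3)c2c1O[C@H](c1ccc(OCc3ccccc3)c(OCc3ccccc3)c1)[C@H](OCc3ccccc3)[C@H]2c1c(OCc3ccccc3)cc(OCc3ccccc3)c2c1O[C@H](c1ccc(OCc3ccccc3)c(OCc3ccccc3)c1)[C@H](OCc3ccccc3)C2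

F9 | step 7 | 4β-(2,4,6-trihydroxyphenyl)-3,5,7,3′,4′-penta-O-benzylepicatechin | C(c3ccccc3)Oc1cc(OCc3ccccc3)c2c(c1)O[C@H](c1ccc(OCc3ccccc3)c(OCc3ccccc3)c1)[C@H](OCc3ccccc3)[C@H]2c1c(O)cc(O)cc1O
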